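## Retrosynthetic overview
- The target comes from the (2S,3R)-triol by peracetylation and selective release of the phenol. The triol comes from the trans-3-(dimethoxymethyl)-2-aryl-2,3-dihydrobenzofuran by hydrolysis and reduction.
- The dihydrofuran ring comes from an iodine(III)-induced oxidative ring contraction of an (S)-2-aryl-2H-chromene. The ring-B carbon shifts from C4 to C3, and the existing C2 centre controls the new C3 centre.
- The pyran ring is formed first, by a catalytic enantioselective dehydrative annulation of a 4-substituted guaiacol with a cinnamaldehyde. This makes the ortho C–C bond and the C2–O bond.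
- Both C6–C3 halves come from 4-bromoguaiacol: a B-alkyl Suzuki coupling with allyl acetate for ring B, and acetylation then a Heck reaction with acrolein for ring A.
- 4-Bromoguaiacol comes from catechol by mono-O-methylation and para-bromination. Ring order: pyran first, then contraction to the dihydrofuran.

The enantiomer of the chiral acid used in step 6 is the one that gives the (S)-chromene. The configuration is checked at compound 14, which is a known natural product.

## Route

Step 1
Reactants: 1 catechol
Product: 2 guaiacol (2-methoxyphenol)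
Conditions: MeI (1.0 equiv), K2CO3 (1.0 equiv), acetone, reflux
Reagents that add atoms: iodomethane CI
Why: Williamson ether synthesis with one equivalent of electrophile alkylates the catechol monoanion, and the mono-ether is separated from neutral veratrole by base extraction.

Step 2
Reactants: 2 guaiacol
Product: 3 4-bromo-2-methoxyphenol
Conditions: NBS (1.0 equiv), MeCN, 0 °C
Reagents that add atoms: N-bromosuccinimide O=C1CCC(=O)N1Br
Why: In this electrophilic aromatic bromination the free OH is the dominant director, and NBS in MeCN substitutes para to it.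

Step 3
Reactants: 3 4-bromo-2-methoxyphenol; 4 allyl acetate
Product: 6 3-(4-hydroxy-3-methoxyphenyl)propyl acetate, via B-(3-acetoxypropyl)-9-BBN 5 (not isolated)
Conditions: 4, 9-BBN (1.1 equiv), THF, 0 °C to rt; then 3, Pd(OAc)2 (2 mol%), SPhos (4 mol%), K3PO4 (3 equiv), H2O, THF, 60 °C
Reagents that add atoms: none
Why: Anti-Markovnikov hydroboration followed by a B-alkyl Suzuki–Miyaura coupling installs the acetoxypropyl chain in one flask, and the electron-rich ligand compensates for the slow oxidative addition of the bromophenoxide.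

Step 4
Reactants: 3 4-bromo-2-methoxyphenol
Product: 7 4-bromo-2-methoxyphenyl acetate
Conditions: Ac2O, pyridine, rt
Reagents that add atoms: acetic anhydride CC(=O)OC(C)=O
Why: O-Acetylation masks the ring-A phenol against iodine(III) and lowers the cation-stabilising and migrating ability of ring A for steps 6 and 7.

Step 5
Reactants: 7 4-bromo-2-methoxyphenyl acetate; 8 acrolein
Product: 9 (E)-3-(4-acetoxy-3-methoxyphenyl)prop-2-enal
Conditions: Pd(OAc)2 (2 mol%), P(o-tol)3 (4 mol%), NaOAc (1.5 equiv), trace hydroquinone, DMA, 100 °C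
Reagents that add atoms: none
Why: In this Mizoroki–Heck reaction, syn insertion and syn β-hydride elimination give the E-enal, and acetate as the base leaves the aryl acetate untouched.

Step 6
Reactants: 6 3-(4-hydroxy-3-methoxyphenyl)propyl acetate; 9 (E)-3-(4-acetoxy-3-methoxyphenyl)prop-2-enal
Product: 11 3-[(2S)-2-(4-acetoxy-3-methoxyphenyl)-8-methoxy-2H-chromen-6-yl]propyl acetate, via benzodioxaborin 10 (not isolated)
Conditions: C6F5B(OH)2 (20 mol%), 3,3'-bis(2,4,6-triisopropylphenyl)-BINOL N-triflylphosphoramide (10 mol%; the antipode that gives (S)-11), 5 Å MS, toluene, 40 °C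
Reagents that add atoms: none
Why: Proposed new method: the boronic acid ties the phenol oxygen and the aldehyde oxygen together and delivers the carbonyl carbon to the only free ortho position (1,2- rather than 1,4-addition), giving racemic 10; the chiral strong acid then ionises its benzylic C–O bond, which erases that stereocentre and gives a vinylogous o-quinone-methide/allyl cation held as a contact ion pair; the phenol oxygen closes on the cinnamyl terminus while the chiral anion accepts its proton, which forms the pyran ring and sets C2; the closest known reaction types are the racemic boronic acid/achiral phosphinic acid co-catalysed phenol–enal chromene annulation and the chiral-ion-pair intramolecular allylic etherification that gives 2H-chromenes, and the merger of the two has not been shown.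

Step 7
Reactants: 11 3-[(2S)-2-(4-acetoxy-3-methoxyphenyl)-8-methoxy-2H-chromen-6-yl]propyl acetate
Product: 12 3-[(2S,3S)-2-(4-acetoxy-3-methoxyphenyl)-3-(dimethoxymethyl)-7-methoxy-2,3-dihydro-1-benzofuran-5-yl]propyl acetate
Conditions: PhI(OH)OTs (1.1 equiv), MeOH, 3 Å MS, –10 to 0 °C, 30 min
Reagents that add atoms: methanol CO
Why: In this iodine(III)-mediated oxidative ring contraction the iodane adds to C3 anti to the C2 aryl group and methanol adds anti at benzylic C4, so in the all-equatorial adduct the C3–I bond is antiperiplanar to C4–C4a; the o-alkoxy-activated ring-B carbon then shifts from C4 to C3 with inversion as PhI leaves (ionic 1,2-aryl shift), methanol traps the methoxycarbenium ion, and C3 ends up trans to the C2 aryl group.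

Step 8
Reactants: 12 3-[(2S,3S)-2-(4-acetoxy-3-methoxyphenyl)-3-(dimethoxymethyl)-7-methoxy-2,3-dihydro-1-benzofuran-5-yl]propyl acetate
Product: 14 4-[(2S,3R)-3-(hydroxymethyl)-5-(3-hydroxypropyl)-7-methoxy-2,3-dihydro-1-benzofuran-2-yl]-2-methoxyphenol, via aldehyde 13 (not isolated)
Conditions: 1 M HCl, THF, rt, extractive work-up; then crude 13, LiAlH4, THF, 0 °C, Rochelle work-up
Reagents that add atoms: water O
Why: Acetal hydrolysis followed by hydride reduction converts C9 to CH2OH and cleaves both acetates; the aldehyde is not purified, any epimerisation at C3 only restores the favoured trans isomer because C2 is untouched, and the descriptor change at C3 (S to R) is only a change in CIP priority.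

Step 9
Reactants: 14 4-[(2S,3R)-3-(hydroxymethyl)-5-(3-hydroxypropyl)-7-methoxy-2,3-dihydro-1-benzofuran-2-yl]-2-methoxyphenol
Product: 16 3-[(2S,3R)-3-(acetoxymethyl)-2-(4-hydroxy-3-methoxyphenyl)-7-methoxy-2,3-dihydro-1-benzofuran-5-yl]propyl acetate, via triacetate 15 (not isolated)
Conditions: Ac2O, pyridine, rt, evaporate; then pyrrolidine (1.2 equiv), CH2Cl2, 0 °C to rt, 30 min
Reagents that add atoms: acetic anhydride CC(=O)OC(C)=O
Why: Peracetylation followed by chemoselective aminolysis works because the aryl acetate is a far better acyl donor than the two primary alkyl acetates, so pyrrolidine frees only the phenol and no stereocentre is touched.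

## Compound list
1 | catechol | Oc1ccccc1O | starting material
2 | guaiacol | COc1ccccc1O | intermediate
3 | 4-bromo-2-methoxyphenol | COc1cc(Br)ccc1O | intermediate
4 | allyl acetate | C=CCOC(C)=O | starting material
5 | 3-(9-borabicyclo[3.3.1]nonan-9-yl)propyl acetate | CC(=O)OCCCB1C2CCCC1CCC2 | intermediate
6 | 3-(4-hydroxy-3-methoxyphenyl)propyl acetate | COc1cc(CCCOC(C)=O)ccc1O | intermediate
7 | 4-bromo-2-methoxyphenyl acetate | COc1cc(Br)ccc1OC(C)=O | intermediate
8 | acrolein | C=CC=O | starting material
9 | (E)-3-(4-acetoxy-3-methoxyphenyl)prop-2-enal | COc1cc(/C=C/C=O)ccc1OC(C)=O | intermediate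
10 | 4-[(E)-2-(4-acetoxy-3-methoxyphenyl)ethenyl]-6-(3-acetoxypropyl)-8-methoxy-2-(pentafluorophenyl)-4H-1,3,2-benzodioxaborin, racemic at C4 | COc1cc(CCCOC(C)=O)cc2c1OB(c1c(F)c(F)c(F)c(F)c1F)OC2/C=C/c1ccc(OC(C)=O)c(OC)c1 | intermediate
11 | 3-[(2S)-2-(4-acetoxy-3-methoxyphenyl)-8-methoxy-2H-chromen-6-yl]propyl acetate | COc1cc([C@H]2Oc3c(OC)cc(CCCOC(C)=O)cc3C=C2)ccc1OC(C)=O | intermediate
12 | 3-[(2S,3S)-2-(4-acetoxy-3-methoxyphenyl)-3-(dimethoxymethyl)-7-methoxy-2,3-dihydro-1-benzofuran-5-yl]propyl acetate | COc1cc([C@H]2Oc3c(OC)cc(CCCOC(C)=O)cc3[C@@H]2C(OC)OC)ccc1OC(C)=O | intermediate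
13 | 3-[(2S,3S)-2-(4-acetoxy-3-methoxyphenyl)-3-formyl-7-methoxy-2,3-dihydro-1-benzofuran-5-yl]propyl acetate | COc1cc([C@H]2Oc3c(OC)cc(CCCOC(C)=O)cc3[C@@H]2C=O)ccc1OC(C)=O | intermediate
14 | 4-[(2S,3R)-3-(hydroxymethyl)-5-(3-hydroxypropyl)-7-methoxy-2,3-dihydro-1-benzofuran-2-yl]-2-methoxyphenol, (7S,8R)-dihydrodehydrodiconiferyl alcohol | COc1cc([C@H]2Oc3c(OC)cc(CCCO)cc3[C@@H]2CO)ccc1O | intermediate
15 | 3-[(2S,3R)-3-(acetoxymethyl)-2-(4-acetoxy-3-methoxyphenyl)-7-methoxy-2,3-dihydro-1-benzofuran-5-yl]propyl acetate | COc1cc([C@H]2Oc3c(OC)cc(CCCOC(C)=O)cc3[C@@H]2COC(C)=O)ccc1OC(C)=O | intermediate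
16 | 3-[(2S,3R)-3-(acetoxymethyl)-2-(4-hydroxy-3-methoxyphenyl)-7-methoxy-2,3-dihydro-1-benzofuran-5-yl]propyl acetate | COc1cc([C@H]2Oc3c(OC)cc(CCCOC(C)=O)cc3[C@@H]2COC(C)=O)ccc1O | target

## Step count
- Total steps: 9
- Longest linear sequence: 8 (steps 1, 2, 4, 5, 6, 7, 8, 9)

## Steps most likely to fail

**Step 6 (the proposed new step).**
- Risks: an uncatalysed thermal o-quinone-methide closure would give racemate. The strong acid could promote conjugate Friedel–Crafts addition. The acid could also re-ionise and so racemise 11.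
- Fallback (known chemistry only): it sets out from 6 and 9 and comes back at 11.
- Magnesium-mediated ortho-formylation of 6 (MgCl2, Et3N, paraformaldehyde, MeCN, reflux) gives 3-(3-formyl-4-hydroxy-5-methoxyphenyl)propyl acetate F1.
- The established iminium/enamine oxa-Michael–aldol condensation of this aldehyde with 9 uses (S)-α,α-diphenylprolinol TMS ether, 2-nitrobenzoic acid, toluene and 4 Å MS at rt. It gives 3-[(2R)-2-(4-acetoxy-3-methoxyphenyl)-3-formyl-8-methoxy-2H-chromen-6-yl]propyl acetate F2.
- This compound has the same spatial arrangement at C2 as 11. The descriptor differs only because of CIP priorities.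
- Tsuji–Wilkinson decarbonylation (RhCl(PPh3)3, toluene, 110 °C) then delivers 11.

**Step 7.**
- Risks: simple 3,4-dimethoxylation, oxidation to the flavylium salt, or migration of ring A or of O1 instead of C4a.
- Fallback: it sets out from 11 and comes back at 12, and it separates the addition from the shift.
- Bromomethoxylation (NBS, MeOH, 0 °C) places bromine anti to the C2 aryl group and methanol anti at C4. It gives 3-[(2R,3S,4R)-2-(4-acetoxy-3-methoxyphenyl)-3-bromo-4,8-dimethoxy-3,4-dihydro-2H-chromen-6-yl]propyl acetate F3, which can be purified.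
- Silver-assisted ionisation (AgBF4, MeOH/CH2Cl2, –20 °C to rt) then triggers the same invertive 1,2-aryl shift. Methanol capture gives 12.

**Step 5.**
- Risks: acrolein polymerises at the temperature that the aryl bromide needs, and double arylation is possible.
- Fallback: it sets out from 7 and comes back at 9.
- Sonogashira coupling with propargyl alcohol (PdCl2(PPh3)2, CuI, Et3N, 60 °C) gives 4-(3-hydroxyprop-1-yn-1-yl)-2-methoxyphenyl acetate F4.
- Ruthenium-catalysed redox isomerisation of this primary propargylic alcohol (indenyl-Ru(PPh3)2Cl, In(OTf)3, camphorsulfonic acid, THF, reflux) gives the E-enal 9.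

## Further compounds
F1 | step 6 | 3-(3-formyl-4-hydroxy-5-methoxyphenyl)propyl acetate | CC(=O)OCCCc1cc(C=O)c(O)c(OC)c1
F2 | step 6 | 3-[(2R)-2-(4-acetoxy-3-methoxyphenyl)-3-formyl-8-methoxy-2H-chromen-6-yl]propyl acetate | COc1cc([C@H]2Oc3c(OC)cc(CCCOC(C)=O)cc3C=C2C=O)ccc1OC(C)=O
F3 | step 7 | 3-[(2R,3S,4R)-2-(4-acetoxy-3-methoxyphenyl)-3-bromo-4,8-dimethoxy-3,4-dihydro-2H-chromen-6-yl]propyl acetate | COc1cc([C@H]2Oc3c(OC)cc(CCCOC(C)=O)cc3[C@@H](OC)[C@@H]2Br)ccc1OC(C)=O
F4 | step 5 | 4-(3-hydroxyprop-1-yn-1-yl)-2-methoxyphenyl acetate | COc1cc(C#CCO)ccc1OC(C)=O
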